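## The problem

Target 21 is an achiral diaryl ether. Its bridging oxygen joins C6 of a methyl benzoate (ring A: C1 ester, C2 prenyloxy, C4 methyl) to C1' of a second benzene ring (ring B: C2' hydroxymethyl, C4' methoxy, C6' prenyloxy). There is no stereocentre, so the synthesis has to solve regiochemistry and functional-group tolerance only. Three of the four positions ortho to the ether oxygen are substituted, which makes a late metal-catalysed union of two finished rings unattractive. In ring A the ester carbon sits at C1 between two oxygen-bearing carbons, whereas electrophiles attack such a ring at C3 or C5, para to an oxygen; C1 therefore has to be reached by a directed process. The two aryl prenyl ethers rule out hydrogenolysis, peracids, strong Brønsted or Lewis acids and prolonged heating. The benzylic alcohol of ring B must be masked against bases and alkylating agents, and as an alkoxide it could attack the ring A ester to close an eight-membered lactone. The ester is flanked by two ortho substituents and would be hard to make or exchange late. The feature that opens the route is that C1–H of a 3-aryloxy-5-methylphenol derivative lies between the C2 and C6 oxygens: a carbonate on the C2 oxygen acidifies C1–H, can pass its methoxycarbonyl group to C1, and leaves the C2 oxygen as a phenoxide ready for prenylation.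

## Retrosynthesis

**21 from 20.** The O–Si bond of the ring B hydroxymethyl group is cut last. The alcohol must be masked through the organolithium step, because an alkoxide would consume base and would be prenylated afterwards. A tert-butyldimethylsilyl ether tolerates lithium amides and allylic bromides and is removed by fluoride, to which prenyl ethers and the hindered ester are indifferent. Compound 20 differs from 21 only in this group. The forward step asks only that the fluoride be buffered, so that no free alkoxide can reach the ring A ester.

**20 from 17 and 2.** In 20 the C1–carbonyl bond of ring A and the O–CH2 bond of the C2 prenyl ether are cut together, which gives aryl methyl carbonate 17 and prenyl bromide 2. The neighbouring cuts are weaker: late esterification of a 2,6-dioxygenated benzoic acid is slow, and forming the diaryl ether on a ring that already carries the ester would couple two ortho-substituted partners. In 17, ring A is a plain 1,3,5-trisubstituted benzene, and the carbon that becomes the ester already hangs on the oxygen that must later be prenylated. The forward reaction must deprotonate C1 selectively with a hindered lithium amide, move the acyl group from oxygen to carbon, and alkylate the released phenoxide in the same flask.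

**17 from 15 and 16.** The carbonate C–O bond is cut to phenol 15 and methyl chloroformate 16. A methyl carbonate is preferred to a tert-butyl carbonate because it delivers the methyl ester of the target directly. A tert-butyl ester would have to be exchanged at a doubly ortho-substituted carbonyl beside two acid-labile prenyl ethers. The forward step is a routine acylation of an unhindered phenol.

**15 from 12.** Ring A is traced back to the racemic cyclohexenone 12, which carries two more hydrogens. This turns the diaryl ether bond into the enol ether bond of a vinylogous ester, which forms by addition–elimination without metal catalysis on a doubly ortho-substituted phenol. It also differentiates the two ring A oxygens from the start (one is the ketone), which a symmetrical resorcinol could not do. The forward step is a dehydrogenation that must spare the prenyl olefin and the electron-rich ring B, which excludes iodine, quinone oxidants and acidic palladium systems; an enolate-based sulfur reagent at low temperature is chosen.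

**12 from 9 and 11; 11 from 10.** The C3–O bond of 12 is cut to ring B phenol 9 and chloroenone 11, and 11 comes from the symmetric dione 10 by chlorination. Both pieces are small. The forward step asks a hindered phenoxide to add to an unhindered β-chloroenone.

**9 from 8 from 7.** Silyl ether 9 comes from diol 8 by selective silylation of the primary alcohol, and 8 from salicylaldehyde 7 by hydride reduction. Keeping the carbon as an aldehyde until here lets it be introduced by ortho-formylation, the most reliable way to place one carbon next to a phenol.

**7 from 6 from 3 from 1 and 2.** The formyl C–C bond of 7 is cut to phenol 6, whose only free ortho position is the required one. The phenol oxygen of 6 is traced to the bromine of aryl bromide 3 through a boron intermediate, and 3 comes from 2-bromo-5-methoxyphenol 1 and prenyl bromide 2. An aldehyde-to-phenol oxidation with a peracid after O-prenylation was set aside because the trisubstituted olefin would be epoxidised; oxidation of a C–B bond with alkaline peroxide does not have this problem. The bromophenol 1 fixes the 1,2,4-oxygen pattern of ring B from the outset.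

## Roads not taken

**Alternative 1:** The cut runs through ring A: C1–C2 and C3–C4 are broken, leading to the 3-carbomethoxy-4-aryloxy-6-methyl-2-pyrone A2 and the ketene acetal A3 (1,1-dimethoxyethene).
- **Forward key step:** The electron-poor diene of A2 and the electron-rich olefin A3 undergo an inverse-demand [4+2] addition. The bridged lactone loses its carboxyl bridge, one methoxy group leaves as the alcohol, and benzoate A1 results.
- **Merits:** The ring A pattern is set by the polarisation of the two partners, not by competition between ring positions. The diaryl ether is made on an activated pyrone carbon, the ester is present from the start, and no organolithium is used.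
- **Weak points:** A1 has a methyl ether at C2 and a benzyl ether at C6' where the target has prenyl ethers, and an aldehyde where the target has the alcohol. At least four steps follow the key step: selective demethylation next to the ester in the presence of the ring B methoxy group, debenzylation, double prenylation and aldehyde reduction. A2 also needs its own multi-step preparation.
- **Comparison:** Alternative 1 is the safer plan for ring A regiochemistry, and its key step has closer precedent than the rearrangement of a methyl carbonate. The chosen plan offers in return the correct oxygen substituents straight from the key flask (17 to 20), a single step from 20 to 21, and a shorter route overall.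

**Alternative 2:** Ring B is cut at C5'–C6', C3'–C4' and C6'–C1', leading to the racemic 4-aryloxycyclobutenone A5 and methoxyethyne A6.
- **Forward key step:** On heating, A5 opens to a vinylketene that adds A6; a second ring opening and a six-electron closure give the diaryl ether A4 with only the C6' oxygen free. Prenylation and desilylation would finish the synthesis.
- **Merits:** The union is convergent, and ring B arrives with the one oxygen that needs a prenyl group already singled out. The orientation of alkoxyalkynes in such benzannulations is dependable.
- **Weak points:** A5 holds the complete ring A, with hindered ester and prenyl ether, through an oxygen on the sp3 carbon of a strained ring, and it has no simple source. Making it requires a finished ring A phenol, so the C1 ester problem is moved elsewhere and not solved. The heating needed for two ring openings invites a Claisen shift of the ring A prenyl ether, and A6 is volatile and unstable.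
- **Comparison:** Alternative 2 is at least as convergent, and its end game (two steps) is practically as short. The chosen plan has commercial building blocks and solves the C1 problem inside the route.

**Alternative 3:** The C6–O bond and the C1–carboxyl bond of ring A are cut together, leading to the silyl triflate A8 (aryne precursor), the ring B phenol A9 as its cesium salt, and carbon dioxide A10.
- **Forward key step:** Fluoride releases the 3-alkoxy aryne from A8; the phenoxide of A9 adds at C6, the aryl anion at C1 is captured by A10, and acid A7 results.
- **Merits:** This is the most convergent road. Two ring A bonds form in one operation between halves of similar size, and the alkoxy group of the aryne steers the oxygen to C6 and the charge to C1.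
- **Weak points:** It is a three-component capture. The aryl anion must meet A10 before it finds a proton. The doubly ortho-substituted phenoxide of A9 is a poor nucleophile and itself binds A10 reversibly. The fluoride that triggers the aryne endangers the silyl ether of A9. A7 then needs esterification, removal of two methoxymethyl ethers with acid, double prenylation and desilylation, and A8 takes several steps to make.
- **Comparison:** Alternative 3 is better in convergence and in bonds formed per step. The chosen plan sets against it an intramolecular acyl transfer with no third component, no fluoride before the last step, and a product (20) that already has the ester and the C2 prenyl ether in final form.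

Key step: step 10

Assumption: compounds 11, 12 and 13 are racemic and drawn without configuration; their single stereocentre becomes the methyl-bearing aromatic carbon in step 8, and the target has no stereocentre.

Abbreviations: prenyl = 3-methylbut-2-en-1-yl; TBS = tert-butyldimethylsilyl; ArB–O = 2-(TBSOCH2)-4-methoxy-6-(prenyloxy)phenoxy, the ring B unit.

## Route

Step 1
Reactants: 1 2-bromo-5-methoxyphenol; 2 prenyl bromide (1-bromo-3-methylbut-2-ene)
Product: 3 1-bromo-4-methoxy-2-(prenyloxy)benzene
Conditions: K2CO3, DMF, rt
Reagents that add atoms: none
Why: Williamson O-alkylation of a phenoxide by a primary allylic bromide; attack at the unhindered CH2 terminus should give the normal prenyl ether, and the aryl bromide is inert.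

Step 2
Reactants: 3 1-bromo-4-methoxy-2-(prenyloxy)benzene
Product: 6 4-methoxy-2-(prenyloxy)phenol, via aryllithium 4 (not isolated), via lithium aryltrimethoxyborate 5 (not isolated)
Conditions: n-BuLi, THF, −78 °C; B(OMe)3, −78 °C → rt; then 30% H2O2, aq NaOH, 0 °C
Reagents that add atoms: hydrogen peroxide, OO
Why: Bromine–lithium exchange at −78 °C is faster than deprotonation of the allylic ether, the aryllithium is trapped as the borate, and alkaline peroxide oxidises the C–B bond by 1,2-aryl migration. Hydroperoxide anion is nucleophilic and should leave the trisubstituted olefin alone, which a peracid-based aldehyde-to-phenol oxidation would not.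

Step 3
Reactants: 6 4-methoxy-2-(prenyloxy)phenol
Product: 7 2-hydroxy-5-methoxy-3-(prenyloxy)benzaldehyde
Conditions: MgCl2, Et3N, (CH2O)n, MeCN, reflux
Reagents that add atoms: paraformaldehyde (as formaldehyde), C=O
Why: Casnati–Skattebøl ortho-formylation; the magnesium phenoxide delivers formaldehyde to the only free ortho position and a second formaldehyde oxidises the hydroxymethyl intermediate by hydride transfer. The method is ortho-specific and is known to work on 2-alkoxyphenols.

Step 4
Reactants: 7 2-hydroxy-5-methoxy-3-(prenyloxy)benzaldehyde
Product: 8 2-(hydroxymethyl)-4-methoxy-6-(prenyloxy)phenol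
Conditions: NaBH4, MeOH, 0 °C
Reagents that add atoms: none
Why: Borohydride reduction of an aryl aldehyde; a near-neutral work-up should avoid ionisation of the electron-rich salicyl alcohol to an ortho-quinone methide.

Step 5
Reactants: 8 2-(hydroxymethyl)-4-methoxy-6-(prenyloxy)phenol
Product: 9 2-(TBSOCH2)-4-methoxy-6-(prenyloxy)phenol
Conditions: TBSCl, imidazole, CH2Cl2, 0 °C
Reagents that add atoms: tert-butyldimethylsilyl chloride, CC(C)(C)[Si](C)(C)Cl
Why: Selective silylation of the primary alcohol over a doubly ortho-substituted, hydrogen-bonded phenol, as is known for salicyl alcohol itself; any aryl silyl ether formed can be removed with K2CO3 in MeOH without loss of the alkyl silyl ether.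

Step 6
Reactants: 10 5-methylcyclohexane-1,3-dione
Product: 11 racemic 3-chloro-5-methylcyclohex-2-en-1-one
Conditions: (COCl)2, cat. DMF, CH2Cl2, 0 °C → rt
Reagents that add atoms: oxalyl chloride, O=C(Cl)C(=O)Cl
Why: Vilsmeier-type conversion of a cyclic 1,3-diketone into its vinylogous acid chloride; the dione is symmetric, so only one chloroenone can form.

Step 7
Reactants: 9 2-(TBSOCH2)-4-methoxy-6-(prenyloxy)phenol; 11 racemic 3-chloro-5-methylcyclohex-2-en-1-one
Product: 12 racemic 3-(ArB–O)-5-methylcyclohex-2-en-1-one
Conditions: Cs2CO3, DMF, 50 °C
Reagents that add atoms: none
Why: Conjugate addition–elimination (vinylogous acyl substitution) of a phenoxide on a β-chloroenone; the electrophilic carbon is unhindered, so the doubly ortho-substituted phenoxide should still add, and the alkyl silyl ether tolerates carbonate base.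

Step 8
Reactants: 12 racemic 3-(ArB–O)-5-methylcyclohex-2-en-1-one
Product: 15 3-(ArB–O)-5-methylphenol, via lithium dienolate 13 (not isolated), via cyclohexadienone 14 (not isolated)
Conditions: LiN(i-Pr)2, THF, −78 °C; then PhS(Cl)=N-t-Bu (enolate added to the reagent), −78 °C → rt
Reagents that add atoms: none
Why: Mukaiyama dehydrogenation: the kinetic α'-enolate of the vinylogous ester attacks sulfur of N-tert-butylbenzenesulfinimidoyl chloride, and the α-sulfilimine eliminates through a five-membered syn transition state to the cross-conjugated dienone, which tautomerises to the phenol. The reagent works at −78 °C and should not touch the prenyl olefin or ring B.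

Step 9
Reactants: 15 3-(ArB–O)-5-methylphenol; 16 methyl chloroformate
Product: 17 3-(ArB–O)-5-methylphenyl methyl carbonate
Conditions: pyridine, CH2Cl2, 0 °C
Reagents that add atoms: none
Why: O-acylation of an unhindered phenol by a chloroformate; nothing else in the molecule is nucleophilic under these conditions.

Step 10
Reactants: 17 3-(ArB–O)-5-methylphenyl methyl carbonate; 2 prenyl bromide
Product: 20 methyl 2-(ArB–O)-4-methyl-6-(prenyloxy)benzoate, via C1 aryllithium 18 (not isolated), via lithium phenoxide 19 (not isolated)
Conditions: LiN(i-Pr)2, THF, −78 °C (17 added to the base); then prenyl bromide, DMPU, −78 → 45 °C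
Reagents that add atoms: none
Why: Lithium diisopropylamide, pre-complexed to the carbonate carbonyl, should remove the C1 proton, the only ring A proton flanked by two oxygen substituents, to give aryllithium 18. The carbanion attacks the carbonate carbonyl through a four-membered transition state and the tetrahedral intermediate collapses with C2–O cleavage, a 1,3 oxygen-to-carbon acyl shift that gives the lithium salt 19 of the methyl salicylate. The closest known reaction type is the anionic ortho-Fries rearrangement of O-aryl carbamates and of aryl tert-butyl carbonates; the methyl carbonate is the same substrate class with a smaller alkoxy group. No ring is closed and no stereocentre is formed. The step needs site selectivity for C1 over C3 and over C5' of ring B: C3 has only one flanking oxygen, and C5' lies between two ether oxygens but has no carbonyl director, so a lithium amide at −78 °C should not deprotonate it. Inverse addition at low temperature keeps the concentration of unreacted carbonate low, so that acyl transfer to the amide or to phenoxide 19 cannot compete with the intramolecular shift. Phenoxide 19 is then O-alkylated at the primary carbon of prenyl bromide once DMPU breaks up the chelated lithium aggregate; the new ester is shielded by two ortho substituents against the amide base.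

Step 11
Reactants: 20 methyl 2-(ArB–O)-4-methyl-6-(prenyloxy)benzoate
Product: 21 methyl 2-[2-(hydroxymethyl)-4-methoxy-6-(prenyloxy)phenoxy]-4-methyl-6-(prenyloxy)benzoate (target)
Conditions: n-Bu4NF, AcOH, THF, 0 °C → rt
Reagents that add atoms: none
Why: Fluoride cleavage of a primary alkyl silyl ether; the acetic acid buffer keeps the freed benzylic alcohol protonated so that it cannot attack the ring A ester to form an eight-membered lactone, and the prenyl ethers and the hindered ester are inert.

## Compound list

1 | 2-bromo-5-methoxyphenol | COc1ccc(Br)c(O)c1 | starting material
2 | prenyl bromide (1-bromo-3-methylbut-2-ene) | CC(C)=CCBr | starting material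
3 | 1-bromo-4-methoxy-2-[(3-methylbut-2-en-1-yl)oxy]benzene | COc1ccc(Br)c(OCC=C(C)C)c1 | intermediate
4 | {4-methoxy-2-[(3-methylbut-2-en-1-yl)oxy]phenyl}lithium (formed in the flask) | [Li]c1ccc(OC)cc1OCC=C(C)C | intermediate
5 | lithium trimethoxy{4-methoxy-2-[(3-methylbut-2-en-1-yl)oxy]phenyl}borate (formed in the flask) | [Li+].CO[B-](OC)(OC)c1ccc(OC)cc1OCC=C(C)C | intermediate
6 | 4-methoxy-2-[(3-methylbut-2-en-1-yl)oxy]phenol | COc1ccc(O)c(OCC=C(C)C)c1 | intermediate
7 | 2-hydroxy-5-methoxy-3-[(3-methylbut-2-en-1-yl)oxy]benzaldehyde | COc1cc(C=O)c(O)c(OCC=C(C)C)c1 | intermediate
8 | 2-(hydroxymethyl)-4-methoxy-6-[(3-methylbut-2-en-1-yl)oxy]phenol | COc1cc(CO)c(O)c(OCC=C(C)C)c1 | intermediate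
9 | 2-({[tert-butyl(dimethyl)silyl]oxy}methyl)-4-methoxy-6-[(3-methylbut-2-en-1-yl)oxy]phenol | COc1cc(CO[Si](C)(C)C(C)(C)C)c(O)c(OCC=C(C)C)c1 | intermediate
10 | 5-methylcyclohexane-1,3-dione | CC1CC(=O)CC(=O)C1 | starting material
11 | racemic 3-chloro-5-methylcyclohex-2-en-1-one | CC1CC(Cl)=CC(=O)C1 | intermediate
12 | racemic 3-[2-({[tert-butyl(dimethyl)silyl]oxy}methyl)-4-methoxy-6-[(3-methylbut-2-en-1-yl)oxy]phenoxy]-5-methylcyclohex-2-en-1-one | CC1CC(=O)C=C(Oc2c(CO[Si](C)(C)C(C)(C)C)cc(OC)cc2OCC=C(C)C)C1 | intermediate
13 | racemic lithium dienolate of 12, deprotonated at C6 (formed in the flask) | [Li]OC1=CC(C)CC(Oc2c(CO[Si](C)(C)C(C)(C)C)cc(OC)cc2OCC=C(C)C)=C1 | intermediate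
14 | 3-[2-({[tert-butyl(dimethyl)silyl]oxy}methyl)-4-methoxy-6-[(3-methylbut-2-en-1-yl)oxy]phenoxy]-5-methylcyclohexa-2,5-dien-1-one (formed in the flask) | CC1=CC(=O)C=C(Oc2c(CO[Si](C)(C)C(C)(C)C)cc(OC)cc2OCC=C(C)C)C1 | intermediate
15 | 3-[2-({[tert-butyl(dimethyl)silyl]oxy}methyl)-4-methoxy-6-[(3-methylbut-2-en-1-yl)oxy]phenoxy]-5-methylphenol | Cc1cc(O)cc(Oc2c(CO[Si](C)(C)C(C)(C)C)cc(OC)cc2OCC=C(C)C)c1 | intermediate
16 | methyl chloroformate | COC(=O)Cl | starting material
17 | 3-[2-({[tert-butyl(dimethyl)silyl]oxy}methyl)-4-methoxy-6-[(3-methylbut-2-en-1-yl)oxy]phenoxy]-5-methylphenyl methyl carbonate | COC(=O)Oc1cc(C)cc(Oc2c(CO[Si](C)(C)C(C)(C)C)cc(OC)cc2OCC=C(C)C)c1 | intermediate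
18 | C1-lithiated 17, lithium between the carbonate and aryloxy oxygens (formed in the flask) | [Li]c1c(OC(=O)OC)cc(C)cc1Oc1c(CO[Si](C)(C)C(C)(C)C)cc(OC)cc1OCC=C(C)C | intermediate
19 | lithium phenoxide of methyl 2-(ring B aryloxy)-6-hydroxy-4-methylbenzoate (formed in the flask) | [Li]Oc1cc(C)cc(Oc2c(CO[Si](C)(C)C(C)(C)C)cc(OC)cc2OCC=C(C)C)c1C(=O)OC | intermediate
20 | methyl 2-[2-({[tert-butyl(dimethyl)silyl]oxy}methyl)-4-methoxy-6-[(3-methylbut-2-en-1-yl)oxy]phenoxy]-4-methyl-6-[(3-methylbut-2-en-1-yl)oxy]benzoate | COC(=O)c1c(OCC=C(C)C)cc(C)cc1Oc1c(CO[Si](C)(C)C(C)(C)C)cc(OC)cc1OCC=C(C)C | intermediate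
21 | methyl 2-[2-(hydroxymethyl)-4-methoxy-6-[(3-methylbut-2-en-1-yl)oxy]phenoxy]-4-methyl-6-[(3-methylbut-2-en-1-yl)oxy]benzoate | COC(=O)c1c(OCC=C(C)C)cc(C)cc1Oc1c(CO)cc(OC)cc1OCC=C(C)C | target

## Step count and least certain steps

Total: 11 steps. Longest linear sequence: 10 steps (steps 1–5 and 7–11, from 1); step 6 is a one-step side branch.

**Step 10 (key step).** The most likely failure is acyl transfer from the methyl carbonate to the amide base or to phenoxide 19 already formed, which would return phenol 15 in place of the C1-acylated product. A methyl carbonate is less shielded than the tert-butyl carbonates and carbamates on which this rearrangement is established. The second weak point is slow O-alkylation of the chelated lithium phenoxide.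
Fallback: it sets out from phenol 15 and returns at 20. Phenol 15 is converted with Et2NCOCl and pyridine into the O-aryl N,N-diethylcarbamate F1. F1 undergoes the well-established anionic ortho-Fries rearrangement with LiN(i-Pr)2 (−78 °C → rt), and the phenoxide is prenylated with 2 and DMPU in the same flask to give the N,N-diethylbenzamide F2. O-Methylation of the amide with Me3OBF4 and hydrolysis of the imidate salt with aqueous Na2CO3 in MeOH then gives methyl ester 20.

**Step 8.** The likely failure is proton transfer from newly formed phenol 15 to unreacted enolate 13, which would stall the dehydrogenation at partial conversion; sulfenylation without elimination is the other possibility. This is why the enolate is added to the reagent.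
Fallback: it sets out from phenol 9 and returns at 15, bypassing 11–14. An Ullmann coupling of 9 with 3-bromo-5-iodotoluene (CuI, picolinic acid, K3PO4, DMSO, 90 °C) at the C–I bond gives the 1-bromo-3-aryloxy-5-methylbenzene F3. Bromine–lithium exchange, borate formation and alkaline peroxide oxidation, as in step 2, then give 15.

**Step 7.** The likely failure is loss of silanolate from the ortho-(silyloxymethyl)phenoxide, with ortho-quinone methide formation, or slow addition of the doubly ortho-substituted phenoxide at the temperature needed.
Fallback: it sets out from aldehyde 7 and returns at 12, with the same number of steps. The phenoxide of 7, which cannot form a quinone methide, is added to 11 (Cs2CO3, DMF) to give the racemic aryloxy-enone aldehyde F4. NaBH4 in MeOH at −40 °C reduces the aldehyde selectively in the presence of the unreactive vinylogous ester to give the racemic benzylic alcohol F5, and TBSCl with imidazole gives 12.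

**Step 2.** The likely failure is proton transfer from the allylic O–CH2 group to the aryllithium, followed by Wittig-type rearrangement, or butylation of the aryllithium by the 1-bromobutane formed in the exchange.
Fallback: it sets out from bromide 3 and returns at 6, with no carbanion involved. Miyaura borylation of 3 (B2pin2, PdCl2(dppf), KOAc, dioxane, 80 °C) gives the aryl pinacol boronate F6, and oxidation with NaBO3·4H2O in THF–water gives 6.

## Further compounds

F1 | step 10 | 3-[2-({[tert-butyl(dimethyl)silyl]oxy}methyl)-4-methoxy-6-[(3-methylbut-2-en-1-yl)oxy]phenoxy]-5-methylphenyl N,N-diethylcarbamate | CCN(CC)C(=O)Oc1cc(C)cc(Oc2c(CO[Si](C)(C)C(C)(C)C)cc(OC)cc2OCC=C(C)C)c1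
F2 | step 10 | 2-[2-({[tert-butyl(dimethyl)silyl]oxy}methyl)-4-methoxy-6-[(3-methylbut-2-en-1-yl)oxy]phenoxy]-N,N-diethyl-4-methyl-6-[(3-methylbut-2-en-1-yl)oxy]benzamide | CCN(CC)C(=O)c1c(OCC=C(C)C)cc(C)cc1Oc1c(CO[Si](C)(C)C(C)(C)C)cc(OC)cc1OCC=C(C)C
F3 | step 8 | 1-bromo-3-[2-({[tert-butyl(dimethyl)silyl]oxy}methyl)-4-methoxy-6-[(3-methylbut-2-en-1-yl)oxy]phenoxy]-5-methylbenzene | Cc1cc(Br)cc(Oc2c(CO[Si](C)(C)C(C)(C)C)cc(OC)cc2OCC=C(C)C)c1
F4 | step 7 | racemic 5-methoxy-2-[(5-methyl-3-oxocyclohex-1-en-1-yl)oxy]-3-[(3-methylbut-2-en-1-yl)oxy]benzaldehyde | CC1CC(=O)C=C(Oc2c(C=O)cc(OC)cc2OCC=C(C)C)C1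
F5 | step 7 | racemic 3-[2-(hydroxymethyl)-4-methoxy-6-[(3-methylbut-2-en-1-yl)oxy]phenoxy]-5-methylcyclohex-2-en-1-one | CC1CC(=O)C=C(Oc2c(CO)cc(OC)cc2OCC=C(C)C)C1
F6 | step 2 | 2-{4-methoxy-2-[(3-methylbut-2-en-1-yl)oxy]phenyl}-4,4,5,5-tetramethyl-1,3,2-dioxaborolane | COc1ccc(B2OC(C)(C)C(C)(C)O2)c(OCC=C(C)C)c1
A1 | alternative 1 | methyl 2-[2-(benzyloxy)-6-formyl-4-methoxyphenoxy]-6-methoxy-4-methylbenzoate | COC(=O)c1c(OC)cc(C)cc1Oc1c(C=O)cc(OC)cc1OCc1ccccc1
A2 | alternative 1 | methyl 4-[2-(benzyloxy)-6-formyl-4-methoxyphenoxy]-6-methyl-2-oxo-2H-pyran-3-carboxylate | COC(=O)C1=C(Oc2c(C=O)cc(OC)cc2OCc2ccccc2)C=C(C)OC1=O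
A3 | alternative 1 | 1,1-dimethoxyethene | COC(=C)OC
A4 | alternative 2 | methyl 2-[2-({[tert-butyl(dimethyl)silyl]oxy}methyl)-6-hydroxy-4-methoxyphenoxy]-4-methyl-6-[(3-methylbut-2-en-1-yl)oxy]benzoate | COC(=O)c1c(OCC=C(C)C)cc(C)cc1Oc1c(CO[Si](C)(C)C(C)(C)C)cc(OC)cc1O
A5 | alternative 2 | racemic methyl 2-{[2-({[tert-butyl(dimethyl)silyl]oxy}methyl)-4-oxocyclobut-2-en-1-yl]oxy}-4-methyl-6-[(3-methylbut-2-en-1-yl)oxy]benzoate | COC(=O)c1c(OCC=C(C)C)cc(C)cc1OC1C(=O)C=C1CO[Si](C)(C)C(C)(C)C
A6 | alternative 2 | methoxyethyne | COC#C
A7 | alternative 3 | 2-[2-({[tert-butyl(dimethyl)silyl]oxy}methyl)-4-methoxy-6-(methoxymethoxy)phenoxy]-6-(methoxymethoxy)-4-methylbenzoic acid | O=C(O)c1c(OCOC)cc(C)cc1Oc1c(CO[Si](C)(C)C(C)(C)C)cc(OC)cc1OCOC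
A8 | alternative 3 | 3-(methoxymethoxy)-5-methyl-2-(trimethylsilyl)phenyl trifluoromethanesulfonate | COCOc1cc(C)cc(OS(=O)(=O)C(F)(F)F)c1[Si](C)(C)C
A9 | alternative 3 | 2-({[tert-butyl(dimethyl)silyl]oxy}methyl)-4-methoxy-6-(methoxymethoxy)phenol | COCOc1cc(OC)cc(CO[Si](C)(C)C(C)(C)C)c1O
A10 | alternative 3 | carbon dioxide | O=C=O
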